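An easy division comes first: target formed, divided by catalyst charged, gives the rounds to target each catalyst has made. Oak is the flask asked about, followed so far, and maple is its earlier, more dilute run.

| flask | starting material | second substrate | capture agent | free catalyst | remark | time |
|---|---|---|---|---|---|---|
| oak | 0.32 M | 2 equiv | 0.032 M | 2.8 mol% | the very flask that is asked about, followed so far |  |
| maple | 0.21 M | 2 equiv | 0.032 M | 2.8 mol% | run made earlier |  |
| flask | 0.32 M | 2.00 equiv | 0.0320 M | 2.8 mol% |  | 8.0 d |

| run | time / h | target / % | starting material / % |
|---|---|---|---|
| oak | 25.0 | 11 | 87 |
| oak | 48.0 | 14 | 85 |
| oak | 72.0 | 17 | 81 |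
| oak | 96.0 | 18 | 76 |
| oak | 120 | 18 | 76 |
| oak | 144 | 19 | 75 |
| maple | 1.00 | 0 | 100 |
| maple | 3.00 | 0 | 95 |
| maple | 6.00 | 1 | 98 |
| maple | 8.00 | 3 | 95 |
| maple | 12.0 | 6 | 95 |
| maple | 15.0 | 5 | 91 |

(scatter of a reading: 1.5 percentage points)

- west: change nothing and wait 4.0 d more
- east: at 8.0 d take out 90% of the target then present, then wait 4.0 d
- north: at 8.0 d add starting material, 50.0% of the amount charged, then wait 4.0 d
- south-east: at 8.0 d add free catalyst, 100% of the amount charged, then wait 4.0 d

- target that was removed still counts
- the earlier runs were read with a standard deviation of 1.5 percentage points
- additions bring no volume worth counting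

- target, in percent of the starting material first charged, at 8.0 d
- which option adds most target ("none" when 2 percentage points or less is all one gets) (west / east / north / south-east / none)
- target present, with what was taken out counted in, in percent of the starting material first charged, after west
- target present, with what was taken out counted in, in percent of the starting material first charged, after north

Oak's target moves from 18% at 96.0 h to 19% at 144 h, a step smaller than the scatter of 1.5 percentage points, while starting material still reads 75%. So oak stalls with starting material at hand, and suspicion falls on the catalyst. Oak's last reading gives about 6.79 rounds to target: this is the turnover budget (turnover number), the target formed per catalyst charged until a flask stalls. My own reckoning therefore puts west, east and north, which bring no new catalyst, under the margin of 2 points. The fresh dose in south-east should bring about 19 points, which is more than that margin.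

The forecast gave 19.5% at 8.0 d (range 18% to 21%), 20% after west, 21% after north, and chose south-east, reasoning that “Fresh catalyst should give several more points”.

The simulation gives 20.5% at 8.0 d, 20.6% after west and 20.6% after north. South-east gains 24 points, against 0.12 points for north and the 19 points reckoned from the budget, so the choice south-east stands.

    starting material + free catalyst ⇌ catalyst intermediate A (K = 2.15 M⁻¹, k = 0.0867 M⁻¹ min⁻¹)
    catalyst intermediate A → free catalyst + target (k = 0.0138 min⁻¹)
    second substrate + free catalyst ⇌ catalyst intermediate B (K = 380 M⁻¹, k = 0.149 M⁻¹ min⁻¹)
    catalyst intermediate B → free catalyst + second product (k = 0.265 min⁻¹)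
    2 second substrate → self-condensation product (k = 2.01 × 10⁻⁴ M⁻¹ min⁻¹)
    catalyst intermediate A + capture agent → trapped intermediate (k = 0.0687 M⁻¹ min⁻¹)

At 192 h the asked flask holds 99.5% of its catalyst as trapped intermediate and 0.351% as free catalyst. Removing the path from catalyst intermediate A and capture agent to trapped intermediate raises target from 20.5% to 83.3%, so this trapping is the main reason for the stall. The budget therefore counts rounds to target before trapping. A neighbour flask, charged with 1.1 mol% of free catalyst and otherwise the same, is allowed 7.47% by the budget, and it gives 7.31%.

(The data are simulated from invented constants; scatter was added.)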